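**Retrosynthetic overview**

1. The α-methylene group is unmasked last from a Mannich base. The 14-membered ring is closed by an intramolecular B-alkyl Suzuki coupling (C8–C9), and C3–C4 comes from an asymmetric alkenylzinc addition to a C3 aldehyde.
2. The ε-lactone comes from Baeyer–Villiger ring expansion of a 2,2,5-trisubstituted cyclohexanone; the quaternary carbon C12 migrates with retention and becomes the tertiary C–O centre.
3. The cyclohexanone comes from Birch dearomatisation of 2-(3-methoxyphenyl)ethanol (anisole ring = C16, C15, C1, C14, C13, C12), then CuH reduction (C1), C-formylation and axial C-methylation (C12), and catalytic asymmetric vinylation (C11).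
4. The C4–C8 piece comes from but-2-yn-1-ol (Z vinyl iodide by hydroalumination and iodination) and a propynyl Grignard reagent.
5. Ring order: six-membered carbocycle (from the arene), then seven-membered lactone, then fourteen-membered carbocycle.

Atom labels C1–C17 are the cembrane numbering of the target, which is (1S,3S,4E,7Z,11R,12S).

Assumption: the sense of induction of (R)-DTBM-SEGPHOS and of (+)-MIB is taken from the closest literature substrates; if a sense turns out reversed, the antipodal ligand is used.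

**Step 1**
Reactants: 1 2-(3-methoxyphenyl)ethanol
Product: 3 3-(2-hydroxyethyl)cyclohex-2-en-1-one, via Birch dienol ether 2 (not isolated)
Conditions: Li, NH3 (l), t-BuOH, THF, −78 to −33 °C; then 2 M HCl, THF, rt
Reagents that add atoms: water, O
Why: Birch reduction dearomatises the anisole to the 1-methoxy-1,4-diene with the alkyl group on a double bond, and acid hydrolysis of the enol ether with conjugation gives the 3-substituted cyclohexenone without forming a stereocentre.

**Step 2**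
Reactants: 3 3-(2-hydroxyethyl)cyclohex-2-en-1-one
Product: 4 3-[2-(triethylsilyloxy)ethyl]cyclohex-2-en-1-one
Conditions: Et3SiCl, imidazole, CH2Cl2, 0 °C to rt
Reagents that add atoms: chlorotriethylsilane, CC[Si](Cl)(CC)CC
Why: Routine silylation protects the primary alcohol as a triethylsilyl ether that survives the basic steps and is later oxidised directly.

**Step 3**
Reactants: 4 3-[2-(triethylsilyloxy)ethyl]cyclohex-2-en-1-one
Product: 6 (3S)-3-[2-(triethylsilyloxy)ethyl]cyclohexan-1-one, via silyl enol ether 5 (not isolated)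
Conditions: Cu(OAc)2·H2O (3 mol %), (R)-DTBM-SEGPHOS (3 mol %), (EtO)2MeSiH, toluene, 0 °C; then 1 M NaOH, THF, 0 °C
Reagents that add atoms: none
Why: Asymmetric conjugate reduction by ligated copper hydride delivers hydride to one enantiotopic face of the β-carbon and sets C1 as S, and the silyl enol ether is hydrolysed on work-up.

**Step 4**
Reactants: 6 (3S)-3-[2-(triethylsilyloxy)ethyl]cyclohexan-1-one
Product: 7 (2Z,5S)-2-(hydroxymethylidene)-5-[2-(triethylsilyloxy)ethyl]cyclohexan-1-one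
Conditions: NaH, HCO2Et, EtOH (cat.), THF, 0 °C to rt; then AcOH
Reagents that add atoms: ethyl formate, CCOC=O
Why: Claisen-type C-formylation under equilibrating conditions occurs at the less hindered α-carbon remote from the side chain (C12) and is driven by formation of the stabilised β-ketoaldehyde enolate.

**Step 5**
Reactants: 7 (2Z,5S)-2-(hydroxymethylidene)-5-[2-(triethylsilyloxy)ethyl]cyclohexan-1-one
Product: 8 (1S,4S)-1-methyl-2-oxo-4-[2-(triethylsilyloxy)ethyl]cyclohexane-1-carbaldehyde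
Conditions: MeI, K2CO3, acetone, 50 °C
Reagents that add atoms: iodomethane, IC
Why: C-Alkylation of the β-ketoaldehyde enolate proceeds by axial attack of iodomethane on the half-chair that keeps the C1 side chain equatorial, so the methyl group ends up cis and the formyl group trans to the side chain (expected dr about 4:1, minor isomer and O-methyl ether removed by chromatography).

**Step 6**
Reactants: 8 (1S,4S)-1-methyl-2-oxo-4-[2-(triethylsilyloxy)ethyl]cyclohexane-1-carbaldehyde
Product: 10 (1R)-1-{(1S,4S)-1-methyl-2-oxo-4-[2-(triethylsilyloxy)ethyl]cyclohexyl}prop-2-en-1-yl acetate, via ethenylzinc alkoxide 9 (not isolated)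
Conditions: Zn(CH=CH2)2, (+)-MIB (10 mol %), toluene, −20 to 0 °C; then Ac2O, DMAP, 0 °C to rt
Reagents that add atoms: divinylzinc, C=C[Zn]C=C; acetic anhydride, CC(=O)OC(C)=O
Why: Amino-alcohol-catalysed asymmetric vinylzinc addition (Oppolzer–Noyori type) attacks only the non-enolisable aldehyde, the ligand sending the vinyl group to the Re face to give 11R under reagent control, and the zinc alkoxide is acetylated in the same flask.

**Step 7**
Reactants: 10 (1R)-1-{(1S,4S)-1-methyl-2-oxo-4-[2-(triethylsilyloxy)ethyl]cyclohexyl}prop-2-en-1-yl acetate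
Product: 11 (1R)-1-{(2S,5S)-2-methyl-7-oxo-5-[2-(triethylsilyloxy)ethyl]oxepan-2-yl}prop-2-en-1-yl acetate
Conditions: mCPBA, NaHCO3, CH2Cl2, 0 °C to rt
Reagents that add atoms: 3-chloroperoxybenzoic acid, OOC(=O)c1cccc(Cl)c1
Why: In this Baeyer–Villiger oxidation the quaternary carbon C12 migrates in preference to the CH2 carbon and with retention, turning the all-carbon stereocentre into the tertiary C–O centre of the ε-lactone, while the electron-poor monosubstituted alkene is epoxidised much more slowly.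

**Step 8**
Reactants: 11 (1R)-1-{(2S,5S)-2-methyl-7-oxo-5-[2-(triethylsilyloxy)ethyl]oxepan-2-yl}prop-2-en-1-yl acetate
Product: 13 (1R)-1-{(2S,5S)-6-[(dimethylamino)methyl]-2-methyl-7-oxo-5-[2-(triethylsilyloxy)ethyl]oxepan-2-yl}prop-2-en-1-yl acetate, via lithium lactone enolate 12 (not isolated)
Conditions: LiN(SiMe3)2, THF, −78 °C; then [Me2N=CH2]I, −78 to 0 °C
Reagents that add atoms: N,N-dimethylmethyleneiminium iodide, C[N+](C)=C.[I-]
Why: The lactone α-CH2 is several pKa units more acidic than the acetate methyl group, so the amide base forms the lactone enolate selectively and a Mannich reaction installs the masked methylene carbon C17 (the new C15 centre is a mixture that is erased in the last step).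

**Step 9**
Reactants: 13 (1R)-1-{(2S,5S)-6-[(dimethylamino)methyl]-2-methyl-7-oxo-5-[2-(triethylsilyloxy)ethyl]oxepan-2-yl}prop-2-en-1-yl acetate
Product: 14 (1R)-1-{(2S,5S)-6-[(dimethylamino)methyl]-2-methyl-7-oxo-5-(2-oxoethyl)oxepan-2-yl}prop-2-en-1-yl acetate
Conditions: (COCl)2, DMSO, CH2Cl2, −78 to −40 °C; then Et3N, −78 to 0 °C
Reagents that add atoms: none
Why: Under Swern conditions the primary triethylsilyl ether is cleaved through the alkoxysulfonium ion and oxidised directly to the aldehyde, while the acetate, lactone and tertiary amine are inert.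

**Step 10**
Reactants: 15 but-2-yn-1-ol
Product: 17 (2Z)-3-iodobut-2-en-1-ol, via cyclic alkenylalanate 16 (not isolated)
Conditions: NaAlH2(OCH2CH2OMe)2, Et2O, 0 °C; then I2, −78 to 0 °C
Reagents that add atoms: iodine, [I][I]
Why: Trans-hydroalumination of the propargylic alcohol through the chelated alkoxyalanate places aluminium on C3 cis to the CH2O group, and iodinolysis with retention gives the Z vinyl iodide.

**Step 11**
Reactants: 17 (2Z)-3-iodobut-2-en-1-ol
Product: 18 (2Z)-1-bromo-3-iodobut-2-ene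
Conditions: PBr3, Et2O, 0 °C
Reagents that add atoms: phosphorus tribromide, BrP(Br)Br
Why: SN2 bromination of the primary allylic alcohol through its phosphite ester leaves the alkene geometry untouched.

**Step 12**
Reactants: 18 (2Z)-1-bromo-3-iodobut-2-ene
Product: 19 (2Z)-2-iodohept-2-en-5-yne
Conditions: CH3C≡CMgBr, CuBr·SMe2 (10 mol %), THF, −20 °C to rt
Reagents that add atoms: prop-1-ynylmagnesium bromide, CC#C[Mg]Br
Why: Copper-catalysed SN2 alkynylation of the primary allylic bromide gives the skipped enyne, the vinyl iodide being inert without palladium and the Z geometry being retained.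

**Step 13**
Reactants: 19 (2Z)-2-iodohept-2-en-5-yne; 14 (1R)-1-{(2S,5S)-6-[(dimethylamino)methyl]-2-methyl-7-oxo-5-(2-oxoethyl)oxepan-2-yl}prop-2-en-1-yl acetate
Product: 22 (1R)-1-{(2S,5S)-6-[(dimethylamino)methyl]-5-[(2S,3E,6Z)-2-hydroxy-7-iodo-3-methylocta-3,6-dien-1-yl]-2-methyl-7-oxooxepan-2-yl}prop-2-en-1-yl acetate, via alkenylzirconocene chloride 20 (not isolated), via alkenyl(methyl)zinc 21 (not isolated)
Conditions: Cp2Zr(H)Cl, CH2Cl2, rt; then ZnMe2, toluene, −65 °C; then (+)-MIB (10 mol %), 14, −30 to 0 °C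
Reagents that add atoms: none
Why: Syn hydrozirconation puts zirconium on the methyl-bearing alkyne carbon (about 9:1), Zr-to-Zn transmetalation (Wipf) gives an alkenylzinc whose amino-alcohol-catalysed addition to the aldehyde occurs on the Re face, setting C3 as S and the C4=C5 bond as E.

**Step 14**
Reactants: 22 (1R)-1-{(2S,5S)-6-[(dimethylamino)methyl]-5-[(2S,3E,6Z)-2-hydroxy-7-iodo-3-methylocta-3,6-dien-1-yl]-2-methyl-7-oxooxepan-2-yl}prop-2-en-1-yl acetate
Product: 24 (1S,3S,4E,7Z,11R,12S)-11-acetoxy-17-(dimethylamino)-3-hydroxycembra-4,7-dien-16,12-olide, via bis(9-BBN) adduct 23 (not isolated)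
Conditions: 9-BBN dimer (3 equiv), THF, rt; then PdCl2(dppf) (10 mol %), Ph3As, Cs2CO3, DMF/THF/H2O, rt, slow addition (2 mM)
Reagents that add atoms: none
Why: 9-BBN hydroborates only the monosubstituted alkene at its terminus (the C3 hydroxyl is O-borylated and freed again on work-up), and the intramolecular B-alkyl Suzuki–Miyaura coupling with the Z vinyl iodide proceeds with retention under high dilution to close the 14-membered ring.

**Step 15**
Reactants: 24 (1S,3S,4E,7Z,11R,12S)-11-acetoxy-17-(dimethylamino)-3-hydroxycembra-4,7-dien-16,12-olide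
Product: 26 (1S,3S,4E,7Z,11R,12S)-11-acetoxy-3-hydroxycembra-4,7,15(17)-trien-16,12-olide, via trimethylammonium iodide 25 (not isolated)
Conditions: MeI, CH2Cl2, rt; then NaHCO3 (aq), rt
Reagents that add atoms: none
Why: N-Methylation turns the amine into a leaving group and mild base triggers E1cB (Hofmann-type) elimination to the α-methylene lactone without touching the acetate or the allylic alcohol.

**Compound list**

1 | 2-(3-methoxyphenyl)ethanol | COc1cccc(CCO)c1 | starting material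
2 | 2-(5-methoxycyclohexa-1,4-dien-1-yl)ethanol | COC1=CCC=C(CCO)C1 | intermediate
3 | 3-(2-hydroxyethyl)cyclohex-2-en-1-one | O=C1C=C(CCO)CCC1 | intermediate
4 | 3-[2-(triethylsilyloxy)ethyl]cyclohex-2-en-1-one | O=C1C=C(CCO[Si](CC)(CC)CC)CCC1 | intermediate
5 | (3S)-1-[diethoxy(methyl)silyloxy]-3-[2-(triethylsilyloxy)ethyl]cyclohex-1-ene | CCO[Si](C)(OCC)OC1=C[C@H](CCO[Si](CC)(CC)CC)CCC1 | intermediate
6 | (3S)-3-[2-(triethylsilyloxy)ethyl]cyclohexan-1-one | O=C1C[C@H](CCO[Si](CC)(CC)CC)CCC1 | intermediate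
7 | (2Z,5S)-2-(hydroxymethylidene)-5-[2-(triethylsilyloxy)ethyl]cyclohexan-1-one | O=C1C[C@H](CCO[Si](CC)(CC)CC)CC/C1=C/O | intermediate
8 | (1S,4S)-1-methyl-2-oxo-4-[2-(triethylsilyloxy)ethyl]cyclohexane-1-carbaldehyde | O=C1C[C@H](CCO[Si](CC)(CC)CC)CC[C@@]1(C)C=O | intermediate
9 | ethenylzinc (1R)-alkoxide of the vinyl adduct of 8 | O=C1C[C@H](CCO[Si](CC)(CC)CC)CC[C@@]1(C)[C@H](O[Zn]C=C)C=C | intermediate
10 | (1R)-1-{(1S,4S)-1-methyl-2-oxo-4-[2-(triethylsilyloxy)ethyl]cyclohexyl}prop-2-en-1-yl acetate | O=C1C[C@H](CCO[Si](CC)(CC)CC)CC[C@@]1(C)[C@H](OC(C)=O)C=C | intermediate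
11 | (1R)-1-{(2S,5S)-2-methyl-7-oxo-5-[2-(triethylsilyloxy)ethyl]oxepan-2-yl}prop-2-en-1-yl acetate | O=C1C[C@H](CCO[Si](CC)(CC)CC)CC[C@@](C)([C@H](OC(C)=O)C=C)O1 | intermediate
12 | lithium enolate of lactone 11 | [Li]OC1=C[C@H](CCO[Si](CC)(CC)CC)CC[C@@](C)([C@H](OC(C)=O)C=C)O1 | intermediate
13 | (1R)-1-{(2S,5S)-6-[(dimethylamino)methyl]-2-methyl-7-oxo-5-[2-(triethylsilyloxy)ethyl]oxepan-2-yl}prop-2-en-1-yl acetate (C6 epimers) | O=C1C(CN(C)C)[C@H](CCO[Si](CC)(CC)CC)CC[C@@](C)([C@H](OC(C)=O)C=C)O1 | intermediate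
14 | (1R)-1-{(2S,5S)-6-[(dimethylamino)methyl]-2-methyl-7-oxo-5-(2-oxoethyl)oxepan-2-yl}prop-2-en-1-yl acetate | O=C1C(CN(C)C)[C@H](CC=O)CC[C@@](C)([C@H](OC(C)=O)C=C)O1 | intermediate
15 | but-2-yn-1-ol | CC#CCO | starting material
16 | sodium 2,2-bis(2-methoxyethoxy)-3-methyl-2,5-dihydro-1,2-oxaluminol-2-uide (cyclic alkenylalanate) | CC1=CCO[Al-]1(OCCOC)OCCOC.[Na+] | intermediate
17 | (2Z)-3-iodobut-2-en-1-ol | C/C(I)=C/CO | intermediate
18 | (2Z)-1-bromo-3-iodobut-2-ene | C/C(I)=C/CBr | intermediate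
19 | (2Z)-2-iodohept-2-en-5-yne | C/C(I)=C/CC#CC | intermediate
20 | chlorobis(cyclopentadienyl)[(2E,5Z)-6-iodohepta-2,5-dien-2-yl]zirconium | C/C(=C\C/C=C(/C)I)[Zr](Cl)(C1C=CC=C1)C1C=CC=C1 | intermediate
21 | [(2E,5Z)-6-iodohepta-2,5-dien-2-yl](methyl)zinc | C/C(=C\C/C=C(/C)I)[Zn]C | intermediate
22 | (1R)-1-{(2S,5S)-6-[(dimethylamino)methyl]-5-[(2S,3E,6Z)-2-hydroxy-7-iodo-3-methylocta-3,6-dien-1-yl]-2-methyl-7-oxooxepan-2-yl}prop-2-en-1-yl acetate | O=C1C(CN(C)C)[C@H](C[C@H](O)/C(C)=C/C/C=C(/C)I)CC[C@@](C)([C@H](OC(C)=O)C=C)O1 | intermediate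
23 | C9-(9-borabicyclo[3.3.1]nonan-9-yl) O3-(9-borabicyclo[3.3.1]nonan-9-yl) adduct of 22 | O=C1C(CN(C)C)[C@H](C[C@H](OB2C3CCCC2CCC3)/C(C)=C/C/C=C(/C)I)CC[C@@](C)([C@H](OC(C)=O)CCB2C3CCCC2CCC3)O1 | intermediate
24 | (1S,3S,4E,7Z,11R,12S)-11-acetoxy-17-(dimethylamino)-3-hydroxycembra-4,7-dien-16,12-olide (C15 epimers) | CN(C)CC1C(=O)O[C@@]2(C)CC[C@H]1C[C@H](O)/C(C)=C/C/C=C(/C)CC[C@H]2OC(C)=O | intermediate
25 | 17-trimethylammonio derivative of 24, iodide salt | C[N+](C)(C)CC1C(=O)O[C@@]2(C)CC[C@H]1C[C@H](O)/C(C)=C/C/C=C(/C)CC[C@H]2OC(C)=O.[I-] | intermediate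
26 | (1S,3S,4E,7Z,11R,12S)-11-acetoxy-3-hydroxycembra-4,7,15(17)-trien-16,12-olide | C=C1C(=O)O[C@@]2(C)CC[C@H]1C[C@H](O)/C(C)=C/C/C=C(/C)CC[C@H]2OC(C)=O | target

**Step count**

Total: 15 steps. Longest linear sequence: 12 steps (steps 1–9 and 13–15); steps 10–12 make the C4–C8 fragment.

**Steps most likely to fail, with fallbacks**

Step 5 (C-methylation at C12). The axial preference is only moderate and O-methylation competes. The fallback sets C12 by a stereospecific 1,2-shift instead of an enolate alkylation; it sets out from 7 and comes back at 8. Deformylative methylenation of 7 (aqueous CH2O, K2CO3) gives (5S)-2-methylidene-5-[2-(triethylsilyloxy)ethyl]cyclohexan-1-one F1. Isomerisation with RhCl3·3H2O (cat.) in EtOH moves the double bond into the ring to give the carvone-type enone (5S)-2-methyl-5-[2-(triethylsilyloxy)ethyl]cyclohex-2-en-1-one F2. CH2=CHMgBr with CeCl3 at −78 °C adds 1,2 and axially, anti to the side chain, to give (1S,5S)-1-ethenyl-2-methyl-5-[2-(triethylsilyloxy)ethyl]cyclohex-2-en-1-ol F3. N-Bromosuccinimide then triggers a bromonium-induced semipinacol rearrangement in which the vinyl group migrates suprafacially from C16 to C12, so it is necessarily trans to the side chain in (2S,3S,5S)-3-bromo-2-ethenyl-2-methyl-5-[2-(triethylsilyloxy)ethyl]cyclohexan-1-one F4. Zn in AcOH removes the bromine to give (2S,5S)-2-ethenyl-2-methyl-5-[2-(triethylsilyloxy)ethyl]cyclohexan-1-one F5, and ozonolysis (O3, then Me2S) turns the vinyl group into the formyl group of 8.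

Step 7 (Baeyer–Villiger oxidation). The ketone is hindered and the vinyl group may be epoxidised at a comparable rate. The fallback expands the ring before any alkene is present; it sets out from 8 and comes back at 11. NaBH4 at −78 °C reduces only the aldehyde to give (2S,5S)-2-(hydroxymethyl)-2-methyl-5-[2-(triethylsilyloxy)ethyl]cyclohexan-1-one F6. mCPBA then gives (4S,7S)-7-(hydroxymethyl)-7-methyl-4-[2-(triethylsilyloxy)ethyl]oxepan-2-one F7 with no alkene to compete. Dess–Martin periodinane gives (2S,5S)-2-methyl-7-oxo-5-[2-(triethylsilyloxy)ethyl]oxepane-2-carbaldehyde F8. Vinylzinc addition with (+)-MIB as in step 6 gives the ethenylzinc alkoxide of the (1R)-vinyl adduct of F8 F9, which is acetylated in the flask to 11.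

Step 14 (B-alkyl Suzuki macrocyclisation). The substrate carries a free hydroxyl, an amine, an acetate and a lactone, and ring closure competes with oligomerisation and protodeboronation. The fallback makes C8–C9 intermolecularly and closes the ring at C3–C4 by a Nozaki–Hiyama–Kishi reaction; it sets out from 13 and 19 and comes back at 24. Hydroboration of 13 with 9-BBN gives the B-alkyl-9-BBN adduct of 13 F10. Suzuki coupling of this with 19 (PdCl2(dppf), Ph3As, Cs2CO3) gives (1R,4Z)-1-{(2S,5S)-6-[(dimethylamino)methyl]-2-methyl-7-oxo-5-[2-(triethylsilyloxy)ethyl]oxepan-2-yl}-4-methylnon-4-en-7-yn-1-yl acetate F11. Cp2Zr(H)Cl in slight excess, with equilibration, gives the alkenylzirconocene chloride of F11 F12, and I2 converts it into (1R,4Z,7E)-1-{(2S,5S)-6-[(dimethylamino)methyl]-2-methyl-7-oxo-5-[2-(triethylsilyloxy)ethyl]oxepan-2-yl}-8-iodo-4-methylnona-4,7-dien-1-yl acetate F13. Swern oxidation of the silyl ether as in step 9 gives (1R,4Z,7E)-1-{(2S,5S)-6-[(dimethylamino)methyl]-2-methyl-7-oxo-5-(2-oxoethyl)oxepan-2-yl}-8-iodo-4-methylnona-4,7-dien-1-yl acetate F14. CrCl2 with NiCl2 (cat.) in DMSO/THF at high dilution then closes the ring to 24; C3 is controlled by a chiral sulfonamide ligand on chromium or, failing that, by oxidation to the enone and oxazaborolidine-catalysed borane reduction.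

**Further compounds**

F1 | step 5 | (5S)-2-methylidene-5-[2-(triethylsilyloxy)ethyl]cyclohexan-1-one | O=C1C[C@H](CCO[Si](CC)(CC)CC)CCC1=C
F2 | step 5 | (5S)-2-methyl-5-[2-(triethylsilyloxy)ethyl]cyclohex-2-en-1-one | O=C1C[C@H](CCO[Si](CC)(CC)CC)CC=C1C
F3 | step 5 | (1S,5S)-1-ethenyl-2-methyl-5-[2-(triethylsilyloxy)ethyl]cyclohex-2-en-1-ol | O[C@]1(C=C)C[C@H](CCO[Si](CC)(CC)CC)CC=C1C
F4 | step 5 | (2S,3S,5S)-3-bromo-2-ethenyl-2-methyl-5-[2-(triethylsilyloxy)ethyl]cyclohexan-1-one | O=C1C[C@H](CCO[Si](CC)(CC)CC)C[C@H](Br)[C@@]1(C)C=C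
F5 | step 5 | (2S,5S)-2-ethenyl-2-methyl-5-[2-(triethylsilyloxy)ethyl]cyclohexan-1-one | O=C1C[C@H](CCO[Si](CC)(CC)CC)CC[C@@]1(C)C=C
F6 | step 7 | (2S,5S)-2-(hydroxymethyl)-2-methyl-5-[2-(triethylsilyloxy)ethyl]cyclohexan-1-one | O=C1C[C@H](CCO[Si](CC)(CC)CC)CC[C@@]1(C)CO
F7 | step 7 | (4S,7S)-7-(hydroxymethyl)-7-methyl-4-[2-(triethylsilyloxy)ethyl]oxepan-2-one | O=C1C[C@H](CCO[Si](CC)(CC)CC)CC[C@@](C)(CO)O1
F8 | step 7 | (2S,5S)-2-methyl-7-oxo-5-[2-(triethylsilyloxy)ethyl]oxepane-2-carbaldehyde | O=C1C[C@H](CCO[Si](CC)(CC)CC)CC[C@@](C)(C=O)O1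
F9 | step 7 | ethenylzinc alkoxide of the (1R)-vinyl adduct of F8 | O=C1C[C@H](CCO[Si](CC)(CC)CC)CC[C@@](C)([C@H](O[Zn]C=C)C=C)O1
F10 | step 14 | B-alkyl-9-BBN adduct of 13 | O=C1C(CN(C)C)[C@H](CCO[Si](CC)(CC)CC)CC[C@@](C)([C@H](OC(C)=O)CCB2C3CCCC2CCC3)O1
F11 | step 14 | (1R,4Z)-1-{(2S,5S)-6-[(dimethylamino)methyl]-2-methyl-7-oxo-5-[2-(triethylsilyloxy)ethyl]oxepan-2-yl}-4-methylnon-4-en-7-yn-1-yl acetate | O=C1C(CN(C)C)[C@H](CCO[Si](CC)(CC)CC)CC[C@@](C)([C@H](OC(C)=O)CC/C(C)=C\CC#CC)O1
F12 | step 14 | alkenylzirconocene chloride of F11 (Zr on the methyl-bearing carbon, E) | O=C1C(CN(C)C)[C@H](CCO[Si](CC)(CC)CC)CC[C@@](C)([C@H](OC(C)=O)CC/C(C)=C\C/C=C(/[Zr](Cl)(C2C=CC=C2)C2C=CC=C2)C)O1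
F13 | step 14 | (1R,4Z,7E)-1-{(2S,5S)-6-[(dimethylamino)methyl]-2-methyl-7-oxo-5-[2-(triethylsilyloxy)ethyl]oxepan-2-yl}-8-iodo-4-methylnona-4,7-dien-1-yl acetate | O=C1C(CN(C)C)[C@H](CCO[Si](CC)(CC)CC)CC[C@@](C)([C@H](OC(C)=O)CC/C(C)=C\C/C=C(/I)C)O1
F14 | step 14 | (1R,4Z,7E)-1-{(2S,5S)-6-[(dimethylamino)methyl]-2-methyl-7-oxo-5-(2-oxoethyl)oxepan-2-yl}-8-iodo-4-methylnona-4,7-dien-1-yl acetate | O=C1C(CN(C)C)[C@H](CC=O)CC[C@@](C)([C@H](OC(C)=O)CC/C(C)=C\C/C=C(/I)C)O1
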